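**Retrosynthetic overview**

1. Locants: Ca = acetoxy-bearing exocyclic carbon; C1 = ring carbon attached to it; C2=C3 (Z) and C4=C5 (E, methyl on C5) = ring alkenes; C6 = ring CH2; C7 = lactone carbinol carbon; C8 = lactone carbonyl; C9 = its α-carbon; C10 = carbon between C7 and C9 that carries the side chain; C11 = side-chain stereocentre.
2. Target 24 ⇐ enal 23 by vinylogous enolisation and O-acetylation; 23 ⇐ silyl ether 21 by desilylation and allylic oxidation.
3. Key disconnection C7–C10: this bond belongs to both the nine-membered carbocycle and the γ-lactone of the 9-oxabicyclo[6.2.1]undecane core. A SmI2 ketyl–enoate cyclisation/lactonisation of open-chain aldehyde dienoate 19 closes the carbocycle first and the lactone second in one operation, and sets C7, C9 and C10 from the bought C11.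
4. Enabling feature: C7 (O-bearing) and C10 are the γ- and β-carbons of the lactone carbonyl C8, which is the retron of a reductive aldehyde/enoate β-carbon coupling; the E-C4=C5 alkene in the tether rules out every smaller ring.
5. 19 ⇐ Stille union (C1–C9) of α-stannyl enoate 6 (from (S)-citronellal) with (Z)-2-iodoallyl ether 16 (carboalumination, allyl–alkynyl coupling, directed trans-hydrostannation).

Key step: step 12

Remark (assumption): (S)-citronellal of high enantiomeric purity is taken as the commercial source of C11, and the target is taken as drawn (7S,9S,10R,11S in the locants above).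

**Route**

Step 1
Reactants: 1 (S)-citronellal
Product: 3 (3S)-3,7-dimethyloct-6-en-1-yne, via alkenyl nonaflate 2 (not isolated)
Conditions: n-C4F9SO2F (NfF), phosphazene base t-BuN=P(pyrrolidino)3 (BTPP, 2.5 equiv), DMF, −20 °C → rt
Reagents that add atoms: none
Why: One-pot enol nonaflation and base-induced elimination of nonaflate (non-homologative aldehyde-to-alkyne conversion) should turn the CH2–CHO unit into C≡CH, while the bought stereocentre, β to the carbonyl, is not deprotonated by the phosphazene base and is carried through unchanged.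

Step 2
Reactants: 3 (3S)-3,7-dimethyloct-6-en-1-yne
Product: 5 methyl (4S)-4,8-dimethylnon-7-en-2-ynoate, via lithium acetylide 4 (not isolated)
Conditions: n-BuLi, THF, −78 °C; then ClCO2Me, −78 → 0 °C
Reagents that add atoms: methyl chloroformate COC(=O)Cl
Why: Deprotonation of the terminal alkyne and C-acylation of the lithium acetylide with the chloroformate (acetylide carboxylation) should give the ynoate.

Step 3
Reactants: 5 methyl (4S)-4,8-dimethylnon-7-en-2-ynoate
Product: 6 methyl (2E,4S)-4,8-dimethyl-2-(tributylstannyl)nona-2,7-dienoate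
Conditions: Bu3SnH, Pd(PPh3)4 (2 mol%), THF, 0 °C → rt
Reagents that add atoms: tributyltin hydride CCCC[SnH](CCCC)CCCC
Why: Palladium-catalysed syn-hydrostannation of an alkynoate places tin on the ester-bearing carbon and hydrogen on the β-carbon, which fixes the alkene with the ester cis to the branched chain.

Step 4
Reactants: 7 (but-3-yn-1-yloxy)(tert-butyl)dimethylsilane
Product: 10 (2E)-5-{[tert-butyl(dimethyl)silyl]oxy}-3-methylpent-2-en-1-ol, via alkenylalane 8 (not isolated), via lithium alanate 9 (not isolated)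
Conditions: Me3Al, Cp2ZrCl2 (20 mol%), CH2Cl2, 0 °C → rt; then n-BuLi, THF, −30 °C; then (CH2O)n, rt
Reagents that add atoms: trimethylaluminium C[Al](C)C; paraformaldehyde (as formaldehyde) C=O
Why: Zirconium-catalysed syn-carboalumination (Negishi carboalumination) adds methyl to the internal and aluminium to the terminal alkyne carbon, and hydroxymethylation of the alanate with formaldehyde proceeds with retention, so the trisubstituted alkene should form as the E isomer.

Step 5
Reactants: 10 (2E)-5-{[tert-butyl(dimethyl)silyl]oxy}-3-methylpent-2-en-1-ol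
Product: 11 {[(3E)-5-bromo-3-methylpent-3-en-1-yl]oxy}(tert-butyl)dimethylsilane
Conditions: CBr4, PPh3, CH2Cl2, 0 °C
Reagents that add atoms: carbon tetrabromide BrC(Br)(Br)Br
Why: Appel bromination of the primary allylic alcohol proceeds by SN2 displacement without allylic transposition and leaves the silyl ether intact.

Step 6
Reactants: 11 {[(3E)-5-bromo-3-methylpent-3-en-1-yl]oxy}(tert-butyl)dimethylsilane; 12 prop-2-yn-1-ol
Product: 13 (5E)-8-{[tert-butyl(dimethyl)silyl]oxy}-6-methyloct-5-en-2-yn-1-ol
Conditions: CuI (10 mol%), NaI (10 mol%), K2CO3, DMF, rt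
Reagents that add atoms: none
Why: Copper-catalysed coupling of the terminal alkyne with the primary allylic bromide (SN2 attack of the copper acetylide at the unhindered carbon) should give the skipped enyne with retention of the E alkene.

Step 7
Reactants: 13 (5E)-8-{[tert-butyl(dimethyl)silyl]oxy}-6-methyloct-5-en-2-yn-1-ol
Product: 15 (2Z,5E)-8-{[tert-butyl(dimethyl)silyl]oxy}-2-iodo-6-methylocta-2,5-dien-1-ol, via vinylstannane 14 (not isolated)
Conditions: [Cp*RuCl]4 (2.5 mol%), Bu3SnH, CH2Cl2, rt; then I2, 0 °C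
Reagents that add atoms: iodine II
Why: Hydroxyl-directed ruthenium-catalysed trans-hydrostannation delivers tin to the alkyne carbon next to the carbinol and hydrogen anti to it, and iododestannylation with retention gives the 2-iodoallylic alcohol with iodine cis to the allylic CH2 chain.

Step 8
Reactants: 15 (2Z,5E)-8-{[tert-butyl(dimethyl)silyl]oxy}-2-iodo-6-methylocta-2,5-dien-1-ol
Product: 16 tert-butyl{[(2Z,5E)-8-{[tert-butyl(dimethyl)silyl]oxy}-2-iodo-6-methylocta-2,5-dien-1-yl]oxy}diphenylsilane
Conditions: TBDPSCl, imidazole, CH2Cl2, rt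
Reagents that add atoms: tert-butyl(chloro)diphenylsilane CC(C)(C)[Si](Cl)(c1ccccc1)c1ccccc1
Why: Silylation of the primary alcohol gives an ether that will survive the later acidic removal of the TBS group.

Step 9
Reactants: 6 methyl (2E,4S)-4,8-dimethyl-2-(tributylstannyl)nona-2,7-dienoate; 16 tert-butyl{[(2Z,5E)-8-{[tert-butyl(dimethyl)silyl]oxy}-2-iodo-6-methylocta-2,5-dien-1-yl]oxy}diphenylsilane
Product: 17 methyl (2Z,4S)-2-[(2E,5E)-8-{[tert-butyl(dimethyl)silyl]oxy}-1-{[tert-butyl(diphenyl)silyl]oxy}-6-methylocta-2,5-dien-2-yl]-4,8-dimethylnona-2,7-dienoate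
Conditions: Pd(PPh3)4 (5 mol%), CuI (10 mol%), CsF (2 equiv), DMF, rt → 40 °C
Reagents that add atoms: none
Why: Stille cross-coupling with copper and fluoride co-activation should join the two hindered alkenyl partners with retention of both geometries, giving the twisted diene ester with the ester cis to the branched chain.

Step 10
Reactants: 17 the bis-silyl dienoate
Product: 18 methyl (2Z,4S)-2-[(2E,5E)-1-{[tert-butyl(diphenyl)silyl]oxy}-8-hydroxy-6-methylocta-2,5-dien-2-yl]-4,8-dimethylnona-2,7-dienoate
Conditions: PPTS (20 mol%), MeOH/CH2Cl2, 0 °C → rt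
Reagents that add atoms: none
Why: Acid-catalysed methanolysis cleaves the primary TBS ether far faster than the bulkier TBDPS ether (selective desilylation).

Step 11
Reactants: 18 the primary alcohol
Product: 19 methyl (2Z,4S)-2-[(2E,5E)-1-{[tert-butyl(diphenyl)silyl]oxy}-6-methyl-8-oxoocta-2,5-dien-2-yl]-4,8-dimethylnona-2,7-dienoate
Conditions: Dess–Martin periodinane, NaHCO3, CH2Cl2, 0 °C; used at once
Reagents that add atoms: none
Why: Buffered Dess–Martin oxidation should give the β,γ-unsaturated aldehyde without migration of the trisubstituted alkene into conjugation.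

Step 12
Reactants: 19 the open-chain aldehyde dienoate
Product: 21 (1S,2E,5E,8S,11R)-2-({[tert-butyl(diphenyl)silyl]oxy}methyl)-6-methyl-11-[(2S)-6-methylhept-5-en-2-yl]-9-oxabicyclo[6.2.1]undeca-2,5-dien-10-one, via hydroxy ester 20 (not isolated)
Conditions: SmI2 (3 equiv), t-BuOH (3 equiv), THF, −78 °C → rt, slow addition of 19 (final 2 mM); then rt until lactonisation is complete
Reagents that add atoms: none
Why: Proposed new method: SmI2 reduces the aldehyde to a trivalent-samarium ketyl that is held by chelation to the ester carbonyl and adds through C7 to the β-carbon C10 of the 2-alkenyl acrylate; the ester- and allyl-stabilised C9 radical is reduced to the samarium dienolate and protonated at C9 by t-BuOH, and the C7 alkoxide then acylates itself on C8 with loss of methanol. The closest known reaction type is the SmI2 ketyl–enoate reductive cyclisation/lactonisation (aldehyde plus acrylate to γ-lactone), established intermolecularly and for five- to eight-membered carbocycles and proposed here for a nine-membered ring. The carbocycle closes in the 9-endo-trig radical mode and the γ-lactone in the 5-exo-trig mode by O-acylation. C10 is controlled by the bought C11 centre through allylic 1,3-strain (in the Z-enoate the C11–H eclipses the alkene and the ketyl should arrive on the methyl face, anti to the homoprenyl chain); C7 is controlled by the chelated bicyclic transition state, in which the Z-enoate geometry puts the side chain on the lactone side of the one-carbon bridge and the tether on the other; C9 is set by protonation on the convex face, which gives the only C9 epimer that can lactonise. The step needs ring-size selectivity, secured by the E-C4=C5 alkene (every smaller ring is impossible) and by the Z-C1=C2 alkene and the chelate (they bring C7 and C10 together), and chemoselectivity over pinacol coupling and simple reduction, secured by high dilution and by the conjugated acceptor that gives a doubly stabilised radical.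

Step 13
Reactants: 21 the bridged lactone silyl ether
Product: 22 (1S,2E,5E,8S,11R)-2-(hydroxymethyl)-6-methyl-11-[(2S)-6-methylhept-5-en-2-yl]-9-oxabicyclo[6.2.1]undeca-2,5-dien-10-one
Conditions: Bu4NF, AcOH (1:1), THF, 0 °C → rt
Reagents that add atoms: none
Why: Buffered fluoride desilylation should remove the TBDPS group without opening the bridged lactone or moving the skipped diene.

Step 14
Reactants: 22 the allylic alcohol
Product: 23 (1S,2E,5E,8S,11R)-6-methyl-11-[(2S)-6-methylhept-5-en-2-yl]-10-oxo-9-oxabicyclo[6.2.1]undeca-2,5-diene-2-carbaldehyde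
Conditions: MnO2, CH2Cl2, rt
Reagents that add atoms: none
Why: MnO2 oxidises the primary allylic alcohol selectively to the enal under neutral conditions (allylic oxidation).

Step 15
Reactants: 23 the enal lactone
Product: 24 target, {(Z)-[(1S,3Z,5E,8S,11R)-6-methyl-11-[(2S)-6-methylhept-5-en-2-yl]-10-oxo-9-oxabicyclo[6.2.1]undeca-3,5-dien-2-ylidene]methyl} acetate
Conditions: Ac2O, Et3N, DMAP (cat.), CH2Cl2, 0 °C → rt
Reagents that add atoms: acetic anhydride CC(=O)OC(C)=O
Why: Vinylogous enolisation of the enal at the doubly allylic C3 methylene followed by O-acetylation (dienol acetate formation) should give the trienyl acetate, because the s-trans enal delivers the acetoxy group cis to C9, the new C2=C3 alkene must be Z inside a nine-membered ring that already holds an E alkene, and the bridgehead C9–H of the lactone is not removed.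

**Compound list**

1 | (S)-citronellal, (3S)-3,7-dimethyloct-6-enal | O=CC[C@@H](C)CCC=C(C)C | starting material
2 | (3S)-3,7-dimethylocta-1,6-dien-1-yl nonafluorobutane-1-sulfonate (alkene isomers) | FC(F)(F)C(F)(F)C(F)(F)C(F)(F)S(=O)(=O)OC=C[C@@H](C)CCC=C(C)C | intermediate
3 | (3S)-3,7-dimethyloct-6-en-1-yne | C#C[C@@H](C)CCC=C(C)C | intermediate
4 | lithium (3S)-3,7-dimethyloct-6-en-1-yn-1-ide | [Li]C#C[C@@H](C)CCC=C(C)C | intermediate
5 | methyl (4S)-4,8-dimethylnon-7-en-2-ynoate | COC(=O)C#C[C@@H](C)CCC=C(C)C | intermediate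
6 | methyl (2E,4S)-4,8-dimethyl-2-(tributylstannyl)nona-2,7-dienoate | COC(=O)/C(=C\[C@@H](C)CCC=C(C)C)[Sn](CCCC)(CCCC)CCCC | intermediate
7 | (but-3-yn-1-yloxy)(tert-butyl)dimethylsilane | C#CCCO[Si](C)(C)C(C)(C)C | starting material
8 | [(1E)-4-{[tert-butyl(dimethyl)silyl]oxy}-2-methylbut-1-en-1-yl]dimethylalane | C[Al](C)/C=C(\C)CCO[Si](C)(C)C(C)(C)C | intermediate
9 | lithium butyl[(1E)-4-{[tert-butyl(dimethyl)silyl]oxy}-2-methylbut-1-en-1-yl]dimethylalanate | [Li+].CCCC[Al-](C)(C)/C=C(\C)CCO[Si](C)(C)C(C)(C)C | intermediate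
10 | (2E)-5-{[tert-butyl(dimethyl)silyl]oxy}-3-methylpent-2-en-1-ol | OC/C=C(\C)CCO[Si](C)(C)C(C)(C)C | intermediate
11 | {[(3E)-5-bromo-3-methylpent-3-en-1-yl]oxy}(tert-butyl)dimethylsilane | BrC/C=C(\C)CCO[Si](C)(C)C(C)(C)C | intermediate
12 | prop-2-yn-1-ol | OCC#C | starting material
13 | (5E)-8-{[tert-butyl(dimethyl)silyl]oxy}-6-methyloct-5-en-2-yn-1-ol | OCC#CC/C=C(\C)CCO[Si](C)(C)C(C)(C)C | intermediate
14 | (2Z,5E)-8-{[tert-butyl(dimethyl)silyl]oxy}-6-methyl-2-(tributylstannyl)octa-2,5-dien-1-ol | OC/C(=C/C/C=C(\C)CCO[Si](C)(C)C(C)(C)C)[Sn](CCCC)(CCCC)CCCC | intermediate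
15 | (2Z,5E)-8-{[tert-butyl(dimethyl)silyl]oxy}-2-iodo-6-methylocta-2,5-dien-1-ol | OC/C(I)=C/C/C=C(\C)CCO[Si](C)(C)C(C)(C)C | intermediate
16 | tert-butyl{[(2Z,5E)-8-{[tert-butyl(dimethyl)silyl]oxy}-2-iodo-6-methylocta-2,5-dien-1-yl]oxy}diphenylsilane | CC(C)(C)[Si](OC/C(I)=C/C/C=C(\C)CCO[Si](C)(C)C(C)(C)C)(c1ccccc1)c1ccccc1 | intermediate
17 | methyl (2Z,4S)-2-[(2E,5E)-8-{[tert-butyl(dimethyl)silyl]oxy}-1-{[tert-butyl(diphenyl)silyl]oxy}-6-methylocta-2,5-dien-2-yl]-4,8-dimethylnona-2,7-dienoate | COC(=O)/C(=C\[C@@H](C)CCC=C(C)C)/C(CO[Si](c1ccccc1)(c1ccccc1)C(C)(C)C)=C\C/C=C(\C)CCO[Si](C)(C)C(C)(C)C | intermediate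
18 | methyl (2Z,4S)-2-[(2E,5E)-1-{[tert-butyl(diphenyl)silyl]oxy}-8-hydroxy-6-methylocta-2,5-dien-2-yl]-4,8-dimethylnona-2,7-dienoate | COC(=O)/C(=C\[C@@H](C)CCC=C(C)C)/C(CO[Si](c1ccccc1)(c1ccccc1)C(C)(C)C)=C\C/C=C(\C)CCO | intermediate
19 | methyl (2Z,4S)-2-[(2E,5E)-1-{[tert-butyl(diphenyl)silyl]oxy}-6-methyl-8-oxoocta-2,5-dien-2-yl]-4,8-dimethylnona-2,7-dienoate | COC(=O)/C(=C\[C@@H](C)CCC=C(C)C)/C(CO[Si](c1ccccc1)(c1ccccc1)C(C)(C)C)=C\C/C=C(\C)CC=O | intermediate
20 | methyl (1S,2E,5E,8S,9R)-2-({[tert-butyl(diphenyl)silyl]oxy}methyl)-8-hydroxy-6-methyl-9-[(2S)-6-methylhept-5-en-2-yl]cyclonona-2,5-diene-1-carboxylate | CC(C)(C)[Si](OC/C1=C/C/C=C(\C)C[C@H](O)[C@H]([C@@H](C)CCC=C(C)C)[C@@H]1C(=O)OC)(c1ccccc1)c1ccccc1 | intermediate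
21 | (1S,2E,5E,8S,11R)-2-({[tert-butyl(diphenyl)silyl]oxy}methyl)-6-methyl-11-[(2S)-6-methylhept-5-en-2-yl]-9-oxabicyclo[6.2.1]undeca-2,5-dien-10-one | CC(C)(C)[Si](OC/C1=C/C/C=C(\C)C[C@@H]2OC(=O)[C@H]1[C@H]2[C@@H](C)CCC=C(C)C)(c1ccccc1)c1ccccc1 | intermediate
22 | (1S,2E,5E,8S,11R)-2-(hydroxymethyl)-6-methyl-11-[(2S)-6-methylhept-5-en-2-yl]-9-oxabicyclo[6.2.1]undeca-2,5-dien-10-one | OC/C1=C/C/C=C(\C)C[C@@H]2OC(=O)[C@H]1[C@H]2[C@@H](C)CCC=C(C)C | intermediate
23 | (1S,2E,5E,8S,11R)-6-methyl-11-[(2S)-6-methylhept-5-en-2-yl]-10-oxo-9-oxabicyclo[6.2.1]undeca-2,5-diene-2-carbaldehyde | O=C/C1=C/C/C=C(\C)C[C@@H]2OC(=O)[C@H]1[C@H]2[C@@H](C)CCC=C(C)C | intermediate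
24 | {(Z)-[(1S,3Z,5E,8S,11R)-6-methyl-11-[(2S)-6-methylhept-5-en-2-yl]-10-oxo-9-oxabicyclo[6.2.1]undeca-3,5-dien-2-ylidene]methyl} acetate (CNP0287742.1) | CC(=O)O/C=C1/C=C\C=C(/C)C[C@@H]2OC(=O)[C@H]1[C@H]2[C@@H](C)CCC=C(C)C | target

**Step count and risks**

Total step count: 15. Longest linear sequence: 12 steps (7 to 24, steps 4–15).

Steps most likely to fail:

1. Step 12 (Proposed new method). Closure of the strained nine-membered ring may be outrun by simple reduction of the aldehyde, conjugate reduction of the dienoate or intermolecular pinacol coupling, and the facial selectivity at C10 may be low. The fallback uses known chemistry, sets out from 17 and returns at 21. Reduction of 17 with i-Bu2AlH (CH2Cl2, −78 °C) should give the allylic alcohol F1. MsCl, 2,4,6-collidine and LiCl in DMF should convert it to the allylic chloride F2. PPTS/MeOH should then remove the TBS group to give the chloro alcohol F3, and Dess–Martin periodinane/NaHCO3 should give the chloro aldehyde F4. An intramolecular Nozaki–Hiyama–Kishi allylation (CrCl2, LiI, THF, high dilution), a reaction type with precedent for nine-membered carbocycles, should form the same C7–C10 bond through the γ-carbon of the allylchromium; its chair transition state gives the required anti relationship of hydroxyl and side chain in the methylidene cyclononadienol F5. Hydroboration of the 1,1-disubstituted alkene with 9-BBN and oxidation with H2O2/NaOH should give the 1,4-diol F6. Oxidative lactonisation with TEMPO/PhI(OAc)2 should return to 21; the C9 epimer that cannot lactonise is removed at this stage.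

2. Step 9. Transmetallation of the hindered α-stannyl enoate may be slow, leading to protodestannylation, cine substitution or loss of the enoate geometry. The fallback reverses the polarity in a Negishi coupling; it sets out from 6 and 16 and returns at 17. Iododestannylation of 6 (I2, CH2Cl2, 0 °C) should give the iodo enoate F7. Iodine–lithium exchange on 16 (t-BuLi, Et2O, −78 °C) should give the alkenyllithium F8, which is trapped at once with ZnCl2 as the alkenylzinc chloride F9. Coupling of F9 with F7 under Pd(PPh3)4 in THF should give 17 with retention at both alkenes.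

3. Step 15. The geometry of the two new C=C bonds may be poorly controlled during enolisation and acylation, or the base may move the skipped diene into other conjugated isomers. The fallback separates enolisation from acylation; it sets out from 23 and returns at 24. Soft enolisation with TMSOTf/Et3N (CH2Cl2, −78 °C) should give the trimethylsilyl trienol ether F10, at which stage geometric isomers can be separated. Fluoride-catalysed acyl exchange with acetyl fluoride (cat. Bu4N[Ph3SiF2], THF, 0 °C) should then give 24 with retention of the enol geometry.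

**Further compounds**

F1 | step 12 | (2Z,4S)-2-[(2E,5E)-8-{[tert-butyl(dimethyl)silyl]oxy}-1-{[tert-butyl(diphenyl)silyl]oxy}-6-methylocta-2,5-dien-2-yl]-4,8-dimethylnona-2,7-dien-1-ol | OC/C(=C\[C@@H](C)CCC=C(C)C)/C(CO[Si](c1ccccc1)(c1ccccc1)C(C)(C)C)=C\C/C=C(\C)CCO[Si](C)(C)C(C)(C)C
F2 | step 12 | allylic chloride of F1 (CH2Cl in place of CH2OH) | ClC/C(=C\[C@@H](C)CCC=C(C)C)/C(CO[Si](c1ccccc1)(c1ccccc1)C(C)(C)C)=C\C/C=C(\C)CCO[Si](C)(C)C(C)(C)C
F3 | step 12 | chloro alcohol (TBS group of F2 removed) | ClC/C(=C\[C@@H](C)CCC=C(C)C)/C(CO[Si](c1ccccc1)(c1ccccc1)C(C)(C)C)=C\C/C=C(\C)CCO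
F4 | step 12 | chloro aldehyde (primary alcohol of F3 oxidised) | ClC/C(=C\[C@@H](C)CCC=C(C)C)/C(CO[Si](c1ccccc1)(c1ccccc1)C(C)(C)C)=C\C/C=C(\C)CC=O
F5 | step 12 | (1S,3E,6E,9R)-7-({[tert-butyl(diphenyl)silyl]oxy}methyl)-3-methyl-8-methylidene-9-[(2S)-6-methylhept-5-en-2-yl]cyclonona-3,6-dien-1-ol | CC(C)(C)[Si](OC/C1=C/C/C=C(\C)C[C@H](O)[C@H]([C@@H](C)CCC=C(C)C)C1=C)(c1ccccc1)c1ccccc1
F6 | step 12 | (1S,3E,6E,8S,9R)-7-({[tert-butyl(diphenyl)silyl]oxy}methyl)-8-(hydroxymethyl)-3-methyl-9-[(2S)-6-methylhept-5-en-2-yl]cyclonona-3,6-dien-1-ol | CC(C)(C)[Si](OC/C1=C/C/C=C(\C)C[C@H](O)[C@H]([C@@H](C)CCC=C(C)C)[C@@H]1CO)(c1ccccc1)c1ccccc1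
F7 | step 9 | methyl (2E,4S)-2-iodo-4,8-dimethylnona-2,7-dienoate | COC(=O)/C(I)=C\[C@@H](C)CCC=C(C)C
F8 | step 9 | alkenyllithium from 16 (Li in place of I) | [Li]/C(CO[Si](c1ccccc1)(c1ccccc1)C(C)(C)C)=C\C/C=C(\C)CCO[Si](C)(C)C(C)(C)C
F9 | step 9 | alkenylzinc chloride from F8 | Cl[Zn]/C(CO[Si](c1ccccc1)(c1ccccc1)C(C)(C)C)=C\C/C=C(\C)CCO[Si](C)(C)C(C)(C)C
F10 | step 15 | trimethylsilyl trienol ether of 23 (OSiMe3 in place of OAc of 24) | C[Si](C)(C)O/C=C1/C=C\C=C(/C)C[C@@H]2OC(=O)[C@H]1[C@H]2[C@@H](C)CCC=C(C)C
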